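In a one-step world G falls for as long as one waits, but in maple it stood at 17.1% at 40.0 min and 17.0% at 180 min.

| flask | G | L | temperature | remark | time |
|---|---|---|---|---|---|
| maple | 0.050 M | 0.01 mol% | 5 °C | the very flask that is asked about, followed so far |  |
| elm | 0.025 M | 0.01 mol% | 0 °C | run made earlier |  |
| flask | 0.050 M | 0.01 mol% | 5 °C |  | 3.0 h |

| run | time / min | Z / % | G / % |
|---|---|---|---|
| maple | 40.0 | 82.8 | 17.1 |
| maple | 80.0 | 84.3 | 17.4 |
| maple | 120 | 82.9 | 17.5 |
| maple | 150 | 82.5 | 16.6 |
| maple | 180 | 82.7 | 17.0 |
| elm | 3.00 | 20.4 | 80.0 |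
| elm | 6.00 | 35.5 | 64.9 |
| elm | 12.0 | 55.0 | 44.0 |
| elm | 20.0 | 68.9 | 30.3 |
| elm | 40.0 | 81.2 | 18.1 |

(readings scatter by 0.5 percentage points)

- grey: at 3.0 h raise the temperature by 10 K, then wait 1.5 h
- violet: at 3.0 h add L, 100% of the amount charged, then wait 1.5 h
- ochre: at 3.0 h add G, 50.0% of the amount charged, then wait 1.5 h
- teal: change nothing and wait 1.5 h more

- amounts and yields of Z count Q too
- given per volume of solution although it is solid: Q
- what is added takes up no volume worth counting
- the earlier runs were read with a standard deviation of 0.5 percentage points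
- what may be going on: G + L -> Z + L; Q <-> Z; L -> J; L -> D

- Z, in percent of the G first charged, at 3.0 h
- the remedy with the largest gain of Z, or "none" below 2 percentage points (grey / violet / ochre / teal / none)
- Z present, in percent of the G first charged, after ochre
- Z present, in percent of the G first charged, after teal

1. I worked with the fraction left, f, which is c_G over its starting value, and asked which given number the outcome hangs on.

2. Time: across those maple readings f moved by 0.1 percentage points, against a scatter of 0.5 points. So the exact hour matters little.

3. The plateau: one maple reading off by 0.5 points shifts f by 2.94% of itself. That is tolerable.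

4. The charge of L: the conversion of G is listed as one-way, so I read the stop as L lost to J and D. I took G as pseudo-first-order, with -ln f growing in step with the L charged. Then half the charge turns f into its square root, 41.2%, a shift of 24 points, larger than the scatter.

5. The number: the mean maple reading gives f = 17.1%. I named the catalyst dose B, the value of -ln f that one charge of L buys in maple before it stops, and read B = 1.76.

6. My reckoning: I put Z at 82.9% at the time asked. Waiting, warming or adding G brings no new dose. Fresh L brings B again, so f falls to 2.93%, a gain of 14 points.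

7. The forecast: 83% now, 83% after ochre, 83% after teal, and violet as the best remedy: “With L dead, waiting, warming, or adding G gives no more Z”.

8. The flask gave 83.1% now, 83.1% after ochre and 83.1% after teal. The best remedy was violet, with a gain of 17 points.

    G + L → Z + L, rate k1*[G]*[L]/(1 + ([G]/Km1) + ([Z]/Kp1)) (16.9 mM, 0.0535 M, k = 1740 M⁻¹ s⁻¹, Ea = 36.0 kJ mol⁻¹)
    Q ⇌ Z, rate k2*(cs2 - [Z]) while solid is left; crystals form when [Z] > cs2 (solubility = 0.850 mM, k = 0.00648 s⁻¹)
    L → J (k = 2.76 × 10⁻⁵ s⁻¹, Ea = 212 kJ mol⁻¹)
    L → D (k = 0.00194 s⁻¹, Ea = 84.0 kJ mol⁻¹)
    (constants at 5 °C)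

In the flask at 180 min, L stood at 0%, D at 98.6% and J at 1.40%, with G at 17%. Z after violet reached 99.6%, above my 97.1%. I then took the neighbour flask with 0.004 mol% of L. Its dose by my rule is 0.706, so f should be 49.4%. That flask starts at c_G 2.96 times the saturation constant 16.9 mM. At 180 min it held Z at 41.0% and G at 59%.

The earlier runs and the new flask are calculated on assumed constants, and the scatter is random.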